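**Retrosynthetic overview**
1. The target comes from hydrogenolysis of two benzyl ethers and a Dakin CHO → OH exchange on a 2-arylchromone whose B ring is 3'-formyl-4'-hydroxy-5'-methoxyphenyl.
2. Key disconnection C2–C1': C-2 of the finished chromone is normally the acceptor carbon. Here it serves as a carbanion (2-zincated chromone, an α-oxyvinyl/acyl-anion-type and β-acylvinyl/homoenolate-type donor) against the C–Br carbon of unprotected 5-bromo-o-vanillin.
3. The chromone comes from an o-hydroxyacetophenone and a one-carbon unit (DMF-DMA enaminone, acid ring closure).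
4. The pentaoxygenated acetophenone comes from phloroacetophenone by 3,5-dibromination, double copper-mediated methoxylation and symmetry-aided bis-benzylation.
5. Ring order: the A ring is bought, the pyranone C ring is closed in step 4, and the B ring is bought and attached in step 5.

Assumption: the target is a flat, achiral flavone with no stereogenic element, so no stereocontrol is needed and the route makes the one structure given.

**Route**

Step 1
Reactants: 1 2',4',6'-trihydroxyacetophenone
Product: 2 1-(3,5-dibromo-2,4,6-trihydroxyphenyl)ethan-1-one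
Conditions: Br2 (2.05 equiv), AcOH, 15 °C → rt
Reagents that add atoms: bromine, BrBr
Why: Electrophilic aromatic bromination, in which the two free ring positions are each activated by three oxygen donors and react far faster than the acetyl α-carbon, so two equivalents stop at the 3,5-dibromide.

Step 2
Reactants: 2 1-(3,5-dibromo-2,4,6-trihydroxyphenyl)ethan-1-one
Product: 3 1-(2,4,6-trihydroxy-3,5-dimethoxyphenyl)ethan-1-one
Conditions: NaOMe (10 equiv, 25% in MeOH), CuBr (0.3 equiv), DMF, 110 °C, N2; then 2 M HCl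
Reagents that add atoms: sodium methoxide, C[O-].[Na+]
Why: Copper(I)-catalysed Ullmann-type methoxylation, in which aryl bromides flanked by phenoxide oxygens (as in 6,8-dibromo-5,7-dihydroxyflavones) exchange Br for OMe without phenol protection and the ketone is inert as part of the polyphenoxide.

Step 3
Reactants: 3 1-(2,4,6-trihydroxy-3,5-dimethoxyphenyl)ethan-1-one
Product: 4 1-[2,4-bis(benzyloxy)-6-hydroxy-3,5-dimethoxyphenyl]ethan-1-one
Conditions: BnBr (2.1 equiv), K2CO3 (2.5 equiv), DMF, rt → 40 °C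
Reagents that add atoms: benzyl bromide, BrCc1ccccc1
Why: Williamson etherification, in which the 2- and 6-OH are equivalent by symmetry, the last ortho-OH stays hydrogen-bonded to the ketone and unreactive after two alkylations, and C-benzylation is excluded because the ring is fully substituted.

Step 4
Reactants: 4 1-[2,4-bis(benzyloxy)-6-hydroxy-3,5-dimethoxyphenyl]ethan-1-one
Product: 6 5,7-bis(benzyloxy)-6,8-dimethoxy-4H-chromen-4-one, via (E)-enaminone 5 (not isolated)
Conditions: Me2NCH(OMe)2 (3 equiv), toluene, 95 °C; evaporate; then conc. HCl, CH2Cl2, rt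
Reagents that add atoms: N,N-dimethylformamide dimethyl acetal, COC(OC)N(C)C
Why: Enaminone chromone synthesis, in which the methyl ketone condenses with the amide acetal and acid then triggers conjugate addition of the free phenol and loss of dimethylamine (addition–elimination) under conditions too mild to cleave the benzyl ethers.

Step 5
Reactants: 6 5,7-bis(benzyloxy)-6,8-dimethoxy-4H-chromen-4-one; 7 5-bromo-2-hydroxy-3-methoxybenzaldehyde
Product: 10 5-[5,7-bis(benzyloxy)-6,8-dimethoxy-4-oxo-4H-chromen-2-yl]-2-hydroxy-3-methoxybenzaldehyde, via chromon-2-ylzinc amide 8 (not isolated), via chromon-2-ylzinc aryloxide 9 (not isolated)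
Conditions: TMP2Zn·2MgCl2·2LiCl (1.1 equiv), THF, −30 °C → rt; then 7 (1.1 equiv), 0 °C; then Pd(OAc)2 (3 mol %), SPhos (6 mol %), 50 °C; aq NH4Cl
Reagents that add atoms: none
Why: Lewis-acid-triggered deprotonative zincation followed by Negishi cross-coupling, in which MgCl2 on the C-4 carbonyl blocks carbonyl-directed C-3 metalation and acidifies C2–H, turning the normally electrophilic C-2 (enone β-carbon, acyl-level carbon of a masked β-keto aldehyde) into a carbanion that joins the electrophilic C–Br carbon of 7, while the second TMP–Zn bond takes up the phenol proton and the resulting RZn(OAr) species is too unreactive to add to the aldehyde.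

Step 6
Reactants: 10 5-[5,7-bis(benzyloxy)-6,8-dimethoxy-4-oxo-4H-chromen-2-yl]-2-hydroxy-3-methoxybenzaldehyde
Product: 12 5,7-bis(benzyloxy)-2-(3,4-dihydroxy-5-methoxyphenyl)-6,8-dimethoxy-4H-chromen-4-one, via aryl formate 11 (not isolated)
Conditions: 30% H2O2 (1.3 equiv), 1 M NaOH (2.5 equiv), THF–H2O, 0 °C → rt, N2; then 1 M HCl
Reagents that add atoms: hydrogen peroxide, OO
Why: Dakin oxidation, in which hydroperoxide adds to the aldehyde, the aryl group migrates with help from the ortho-phenoxide, the formate is saponified in situ, and the 4'-phenoxide conjugated with C-2 protects the flavone double bond from nucleophilic epoxidation.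

Step 7
Reactants: 12 5,7-bis(benzyloxy)-2-(3,4-dihydroxy-5-methoxyphenyl)-6,8-dimethoxy-4H-chromen-4-one
Product: 13 5,7,3',4'-tetrahydroxy-6,8,5'-trimethoxyflavone
Conditions: H2 (1 atm), 10% Pd/C, THF–MeOH, rt
Reagents that add atoms: none
Why: Catalytic hydrogenolysis cleaves only the two benzylic C–O bonds, while the methyl ethers and the vinylogous-ester C2=C3 bond of the flavone survive at 1 atm and room temperature.

**Compound list**
1 | 2',4',6'-trihydroxyacetophenone | CC(=O)c1c(O)cc(O)cc1O | starting material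
2 | 1-(3,5-dibromo-2,4,6-trihydroxyphenyl)ethan-1-one | CC(=O)c1c(O)c(Br)c(O)c(Br)c1O | intermediate
3 | 1-(2,4,6-trihydroxy-3,5-dimethoxyphenyl)ethan-1-one | CC(=O)c1c(O)c(OC)c(O)c(OC)c1O | intermediate
4 | 1-[2,4-bis(benzyloxy)-6-hydroxy-3,5-dimethoxyphenyl]ethan-1-one | CC(=O)c1c(O)c(OC)c(OCc2ccccc2)c(OC)c1OCc1ccccc1 | intermediate
5 | (E)-1-[2,4-bis(benzyloxy)-6-hydroxy-3,5-dimethoxyphenyl]-3-(dimethylamino)prop-2-en-1-one (not isolated) | CN(C)/C=C/C(=O)c1c(O)c(OC)c(OCc2ccccc2)c(OC)c1OCc1ccccc1 | intermediate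
6 | 5,7-bis(benzyloxy)-6,8-dimethoxy-4H-chromen-4-one | O=c1ccoc2c(OC)c(OCc3ccccc3)c(OC)c(OCc3ccccc3)c12 | intermediate
7 | 5-bromo-2-hydroxy-3-methoxybenzaldehyde (5-bromo-o-vanillin) | COc1cc(Br)cc(C=O)c1O | starting material
8 | [5,7-bis(benzyloxy)-6,8-dimethoxy-4-oxo-4H-chromen-2-yl](2,2,6,6-tetramethylpiperidin-1-yl)zinc (not isolated) | CC1(C)CCCC(C)(C)N1[Zn]c1cc(=O)c2c(OCc3ccccc3)c(OC)c(OCc3ccccc3)c(OC)c2o1 | intermediate
9 | [5,7-bis(benzyloxy)-6,8-dimethoxy-4-oxo-4H-chromen-2-yl]zinc 4-bromo-2-formyl-6-methoxyphenoxide (not isolated) | COc1cc(Br)cc(C=O)c1O[Zn]c1cc(=O)c2c(OCc3ccccc3)c(OC)c(OCc3ccccc3)c(OC)c2o1 | intermediate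
10 | 5-[5,7-bis(benzyloxy)-6,8-dimethoxy-4-oxo-4H-chromen-2-yl]-2-hydroxy-3-methoxybenzaldehyde | COc1cc(-c2cc(=O)c3c(OCc4ccccc4)c(OC)c(OCc4ccccc4)c(OC)c3o2)cc(C=O)c1O | intermediate
11 | 5-[5,7-bis(benzyloxy)-6,8-dimethoxy-4-oxo-4H-chromen-2-yl]-2-hydroxy-3-methoxyphenyl formate (not isolated) | COc1cc(-c2cc(=O)c3c(OCc4ccccc4)c(OC)c(OCc4ccccc4)c(OC)c3o2)cc(OC=O)c1O | intermediate
12 | 5,7-bis(benzyloxy)-2-(3,4-dihydroxy-5-methoxyphenyl)-6,8-dimethoxy-4H-chromen-4-one | COc1cc(-c2cc(=O)c3c(OCc4ccccc4)c(OC)c(OCc4ccccc4)c(OC)c3o2)cc(O)c1O | intermediate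
13 | 5,7,3',4'-tetrahydroxy-6,8,5'-trimethoxyflavone | COc1cc(-c2cc(=O)c3c(O)c(OC)c(O)c(OC)c3o2)cc(O)c1O | target

**Totals**
Total step count: 7. Longest linear sequence: 7 (1 → 2 → 3 → 4 → 6 → 10 → 12 → 13). Compound 7 is bought and used as such.

**Three steps most likely to fail**

Step 5 (C-2 zincation and coupling with the unprotected partner). The risks are loss of the C–Zn bond to the phenol proton, MgCl2-promoted addition to the aldehyde, and slow oxidative addition of the electron-rich zinc phenoxide.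
- The fallback sets out from 7 and comes back to the route at 13. The oxidation is moved in front of the coupling and the partner is fully masked.
- Dakin oxidation of 7 (H2O2, NaOH) passes through 5-bromo-2-hydroxy-3-methoxyphenyl formate F1 to 5-bromo-3-methoxybenzene-1,2-diol F2.
- BnBr/K2CO3 in DMF then gives 1,2-bis(benzyloxy)-5-bromo-3-methoxybenzene F3, which has neither an acidic proton nor a carbonyl group.
- F3 is coupled with zinc reagent 8 under the same Pd/SPhos catalysis to 5,7-bis(benzyloxy)-2-[3,4-bis(benzyloxy)-5-methoxyphenyl]-6,8-dimethoxy-4H-chromen-4-one F4.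
- Hydrogenolysis of all four benzyl ethers gives 13. This bypasses step 6 and costs one step more overall.

Step 2 (double methoxylation of a trianionic, very electron-rich dibromide). The risks are hydrodebromination and air oxidation of the product phenoxide.
- The fallback sets out from 2 and comes back at 4. Protection and C–O coupling change places, so copper meets a mono-phenol instead of a triphenoxide.
- Compound 2 is bis-benzylated (BnBr, K2CO3, DMF) to 1-[2,4-bis(benzyloxy)-3,5-dibromo-6-hydroxyphenyl]ethan-1-one F5.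
- Both bromides of F5 are then exchanged with NaOMe under ligand-accelerated copper catalysis (CuI, 3,4,7,8-tetramethyl-1,10-phenanthroline, MeOH–toluene, 110 °C). This gives 4 directly with no change in step count.

Step 6 (alkaline peroxide on a flavone that yields an oxidisable catechol). The risks are over-oxidation of the catechol and attack of base or peroxide on the pyranone.
- The fallback sets out from 10 and comes back at 13. The nucleophilic alkaline oxidation is replaced by an electrophilic peracid oxidation on a fully etherified substrate, so no free catechol exists until the last step.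
- Compound 10 is benzylated to 2-(benzyloxy)-5-[5,7-bis(benzyloxy)-6,8-dimethoxy-4-oxo-4H-chromen-2-yl]-3-methoxybenzaldehyde F6.
- Baeyer–Villiger oxidation (mCPBA, NaHCO3, CH2Cl2) gives 2-(benzyloxy)-5-[5,7-bis(benzyloxy)-6,8-dimethoxy-4-oxo-4H-chromen-2-yl]-3-methoxyphenyl formate F7.
- Methanolysis (K2CO3, MeOH) gives 5,7-bis(benzyloxy)-2-[4-(benzyloxy)-3-hydroxy-5-methoxyphenyl]-6,8-dimethoxy-4H-chromen-4-one F8.
- Hydrogenolysis of the three benzyl ethers gives 13.

**Further compounds**
F1 | step 5 | 5-bromo-2-hydroxy-3-methoxyphenyl formate | COc1cc(Br)cc(OC=O)c1O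
F2 | step 5 | 5-bromo-3-methoxybenzene-1,2-diol | COc1cc(Br)cc(O)c1O
F3 | step 5 | 1,2-bis(benzyloxy)-5-bromo-3-methoxybenzene | COc1cc(Br)cc(OCc2ccccc2)c1OCc1ccccc1
F4 | step 5 | 5,7-bis(benzyloxy)-2-[3,4-bis(benzyloxy)-5-methoxyphenyl]-6,8-dimethoxy-4H-chromen-4-one | COc1cc(-c2cc(=O)c3c(OCc4ccccc4)c(OC)c(OCc4ccccc4)c(OC)c3o2)cc(OCc2ccccc2)c1OCc1ccccc1
F5 | step 2 | 1-[2,4-bis(benzyloxy)-3,5-dibromo-6-hydroxyphenyl]ethan-1-one | CC(=O)c1c(O)c(Br)c(OCc2ccccc2)c(Br)c1OCc1ccccc1
F6 | step 6 | 2-(benzyloxy)-5-[5,7-bis(benzyloxy)-6,8-dimethoxy-4-oxo-4H-chromen-2-yl]-3-methoxybenzaldehyde | COc1cc(-c2cc(=O)c3c(OCc4ccccc4)c(OC)c(OCc4ccccc4)c(OC)c3o2)cc(C=O)c1OCc1ccccc1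
F7 | step 6 | 2-(benzyloxy)-5-[5,7-bis(benzyloxy)-6,8-dimethoxy-4-oxo-4H-chromen-2-yl]-3-methoxyphenyl formate | COc1cc(-c2cc(=O)c3c(OCc4ccccc4)c(OC)c(OCc4ccccc4)c(OC)c3o2)cc(OC=O)c1OCc1ccccc1
F8 | step 6 | 5,7-bis(benzyloxy)-2-[4-(benzyloxy)-3-hydroxy-5-methoxyphenyl]-6,8-dimethoxy-4H-chromen-4-one | COc1cc(-c2cc(=O)c3c(OCc4ccccc4)c(OC)c(OCc4ccccc4)c(OC)c3o2)cc(O)c1OCc1ccccc1
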